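**Plan**
1. Side-chain locants: C1' is the benzylic CH2, C2' the C=O, C23' the CH3. Retrosynthetic cuts, in order: the two O–CH3 bonds of a dimethyl ether precursor, then C7'–C8' in the middle of the chain, then C2'–C3' in the aryl half.
2. Enabling feature: C7' and C8' are plain CH2 groups inside the unbranched, heteroatom-free run C3'–C23'. Each side of the cut is therefore a primary alkyl radical, that is, a straight-chain carboxylic acid with one sacrificial carbon (a C17 fatty acid and an 8-aryl-7-oxooctanoic acid).
3. The C2' ketone lies exactly five CH2 groups from the cut, so C3'–C7' plus the sacrificial carboxyl carbon are the six ring carbons of cyclohexanone, which serves as a temporary ring.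
4. Forward order: an arylacetyl chloride C-acylates a cyclohexanone enamine (C2'–C3'). Hydroxide opens the ring (retro-Claisen) and both acids become N-hydroxyphthalimide esters. A Ni-electrocatalytic doubly decarboxylative coupling then joins C7' to C8' and brings in 16 of the 23 chain carbons, and BBr3 frees the resorcinol.
5. Helpers and their removal: the ring (step 3), two CO2/phthalimide units (step 6), two methyl ethers (step 7). The benzene ring is bought; no ring of the target is built.
6. Stereochemistry: the target has no stereocentre and no stereogenic double bond, so none has to be set.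

Key step: step 6

Remark: the target is achiral, so the request for a single enantiomer is met trivially. The one labile centre on the way (ring C2 of diketone 5) is racemic and enolisable and disappears in step 3.

**Step 1**
Reactants: 1 3,5-dimethoxyphenylacetic acid
Product: 2 3,5-dimethoxyphenylacetyl chloride
Conditions: (COCl)2 (1.2 equiv), DMF (cat.), CH2Cl2, 0 °C to rt; evaporate, use crude
Reagents that add atoms: oxalyl chloride, O=C(Cl)C(=O)Cl
Why: DMF-catalysed (Vilsmeier-type) acid chloride formation is mild and free of Lewis acid, so the electron-rich dimethoxyarene should be left untouched and the volatile by-products allow use of the crude chloride.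

**Step 2**
Reactants: 2 3,5-dimethoxyphenylacetyl chloride; 3 4-(cyclohex-1-en-1-yl)morpholine (1-morpholinocyclohexene)
Product: 5 2-[(3,5-dimethoxyphenyl)acetyl]cyclohexan-1-one, via acylated enamine 4 (not isolated)
Conditions: Et3N (1.1 equiv), CH2Cl2, 0 °C to rt; then 2 M aq. HCl, rt, vigorous stirring
Reagents that add atoms: water, O
Why: Stork enamine C-acylation, in which the β-carbon of the enamine attacks the acid chloride (or the derived arylketene, whose cycloadduct opens to the same vinylogous amide) and cold dilute acid hydrolyses it to the 1,3-diketone; the new ring centre is enolisable, obtained racemic and destroyed in step 3.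

**Step 3**
Reactants: 5 2-[(3,5-dimethoxyphenyl)acetyl]cyclohexan-1-one
Product: 6 8-(3,5-dimethoxyphenyl)-7-oxooctanoic acid
Conditions: NaOH (3 equiv), EtOH/H2O, reflux; then aq. HCl to pH 2
Reagents that add atoms: sodium hydroxide, [Na+].[OH-]
Why: Retro-Claisen cleavage of a 2-acylcyclohexanone (the classical six-carbon chain extension), in which hydroxide should add preferentially to the more electrophilic ring carbonyl and expel the enolate of the benzyl ketone, opening the temporary ring to the 7-oxo acid.

**Step 4**
Reactants: 6 8-(3,5-dimethoxyphenyl)-7-oxooctanoic acid
Product: 7 1,3-dioxoisoindolin-2-yl 8-(3,5-dimethoxyphenyl)-7-oxooctanoate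
Conditions: N-hydroxyphthalimide (1.05 equiv), DIC (1.1 equiv), DMAP (cat.), CH2Cl2, rt
Reagents that add atoms: N-hydroxyphthalimide, O=C1c2ccccc2C(=O)N1O
Why: Steglich-type carbodiimide esterification gives the redox-active ester under nearly neutral conditions, so the ketone and arene are spectators and the activated ester should not re-close onto C6 in a Dieckmann-type reaction.

**Step 5**
Reactants: 8 heptadecanoic acid
Product: 9 1,3-dioxoisoindolin-2-yl heptadecanoate
Conditions: N-hydroxyphthalimide (1.05 equiv), DIC (1.1 equiv), DMAP (cat.), CH2Cl2, rt
Reagents that add atoms: N-hydroxyphthalimide, O=C1c2ccccc2C(=O)N1O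
Why: The same Steglich-type carbodiimide esterification on an unfunctionalised fatty acid gives a crystalline redox-active ester that can be made in bulk.

**Step 6**
Reactants: 7 1,3-dioxoisoindolin-2-yl 8-(3,5-dimethoxyphenyl)-7-oxooctanoate; 9 1,3-dioxoisoindolin-2-yl heptadecanoate (3 equiv)
Product: 10 1-(3,5-dimethoxyphenyl)tricosan-2-one
Conditions: NiCl2·6H2O (20 mol %), 4,4',4''-tri-tert-butyl-2,2':6',2''-terpyridine (20 mol %), NaI, DMF, undivided cell, Zn(+)/RVC(−), constant current, rt; aq. HCl work-up
Reagents that add atoms: none
Why: Cathodically generated low-valent Ni(terpyridine) transfers one electron to each phthalimide ester, whose radical anion loses phthalimide anion and CO2 to give the primary radicals C16H33• and •CH2(CH2)4C(O)CH2Ar; successive capture of both at nickel gives a dialkyl-Ni(III) species that forms C7'–C8' by reductive elimination, while the zinc anode supplies the electrons. The closest known reaction type is the Ni-electrocatalytic doubly decarboxylative sp3–sp3 cross-coupling of two redox-active esters, the reductive counterpart of a mixed Kolbe electrolysis, which is established for pairs of primary alkyl esters carrying ketones and arenes. No ring is closed and no stereocentre is formed. The selectivity needed is cross- over homo-coupling of two electronically alike primary radicals; it is only statistical, so the cheap ester 9 is used in excess to channel 7 into the cross product, and the three possible products (hydrocarbon, mono-aryl ketone, bis-aryl diketone) differ enough in polarity to be separated on silica. Chemoselectivity comes from the reductive regime: the 1,3-dimethoxyarene, which would be oxidised before a carboxylate at a Kolbe anode, and the C2' ketone, which is reduced only at much more negative potential than the nickel catalyst, are both spectators. The only intramolecular escapes of the keto radical, 1,5-H transfer from C3'–H and reversible 6-exo addition to the C2' carbonyl, are slow for a primary alkyl radical compared with capture by nickel at this catalyst loading.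

**Step 7**
Reactants: 10 1-(3,5-dimethoxyphenyl)tricosan-2-one
Product: 11 5-(2'-oxotricosyl)resorcinol [1-(3,5-dihydroxyphenyl)tricosan-2-one]
Conditions: BBr3 (4 equiv), CH2Cl2, −78 °C to rt; then ice/H2O
Reagents that add atoms: none
Why: BBr3 aryl methyl ether cleavage, in which boron binds each methoxy oxygen and bromide removes the methyl group by SN2, one extra equivalent being allowed for reversible complexation of the ketone, which cannot close onto the ring because its carbonyl carbon is only two atoms from the arene.

**Compound list**
1 | 3,5-dimethoxyphenylacetic acid | COc1cc(CC(=O)O)cc(OC)c1 | starting material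
2 | 3,5-dimethoxyphenylacetyl chloride | COc1cc(CC(=O)Cl)cc(OC)c1 | intermediate
3 | 4-(cyclohex-1-en-1-yl)morpholine | C1CCC(=CC1)N2CCOCC2 | starting material
4 | 2-(3,5-dimethoxyphenyl)-1-[2-(morpholin-4-yl)cyclohex-1-en-1-yl]ethan-1-one (acylated enamine) | COc1cc(CC(=O)C2=C(N3CCOCC3)CCCC2)cc(OC)c1 | intermediate
5 | 2-[(3,5-dimethoxyphenyl)acetyl]cyclohexan-1-one (racemic, enolisable) | COc1cc(CC(=O)C2CCCCC2=O)cc(OC)c1 | intermediate
6 | 8-(3,5-dimethoxyphenyl)-7-oxooctanoic acid | COc1cc(CC(=O)CCCCCC(=O)O)cc(OC)c1 | intermediate
7 | 1,3-dioxoisoindolin-2-yl 8-(3,5-dimethoxyphenyl)-7-oxooctanoate | COc1cc(CC(=O)CCCCCC(=O)ON2C(=O)c3ccccc3C2=O)cc(OC)c1 | intermediate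
8 | heptadecanoic acid | CCCCCCCCCCCCCCCCC(=O)O | starting material
9 | 1,3-dioxoisoindolin-2-yl heptadecanoate | CCCCCCCCCCCCCCCCC(=O)ON1C(=O)c2ccccc2C1=O | intermediate
10 | 1-(3,5-dimethoxyphenyl)tricosan-2-one | CCCCCCCCCCCCCCCCCCCCCC(=O)Cc1cc(OC)cc(OC)c1 | intermediate
11 | 5-(2'-oxotricosyl)resorcinol | CCCCCCCCCCCCCCCCCCCCCC(=O)Cc1cc(O)cc(O)c1 | target

**Step count**
- Total step count: 7.
- Longest linear sequence: 6 (steps 1, 2, 3, 4, 6, 7). Step 5 is a one-step side branch.

**Steps most likely to fail**

**Step 6.**
- What may go wrong: statistical homo-coupling of either radical; loss of the primary radicals by hydrogen abstraction before capture at nickel; base-induced re-closure of the activated ester onto C6.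
- Fallback: it sets out from 7 and comes back at 10. 1-Bromohexadecane is converted with magnesium in THF into hexadecylmagnesium bromide F1. Complete transmetalation with ZnCl2 (0.5 equiv) gives dihexadecylzinc F2. F2 is then coupled with 7 in a Ni-catalysed decarboxylative alkyl–alkyl Negishi reaction (NiCl2·glyme, 4,4'-di-tert-butyl-2,2'-bipyridine, THF/DMF, rt) to give 10.
- Why this differs: pairing one radical precursor with one organometallic nucleophile makes the cross-coupling intrinsic instead of statistical. A diorganozinc should not add to the ketone at room temperature.

**Step 3.**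
- What may go wrong: hydroxide attack at the exocyclic instead of the ring carbonyl, which strips the arylacetyl group off again; base-induced self-condensation of the benzyl ketone.
- Fallback: it avoids the temporary ring, sets out from 1 and comes back at 6. Acid 1 is doubly deprotonated with iPrMgCl (2.1 equiv, THF) to the magnesium enediolate. This is C-acylated at low temperature with commercial methyl 7-chloro-7-oxoheptanoate to give 2-(3,5-dimethoxyphenyl)-9-methoxy-3,9-dioxononanoic acid F3. On acidic work-up and gentle warming this β-keto acid decarboxylates to methyl 8-(3,5-dimethoxyphenyl)-7-oxooctanoate F4. Saponification (LiOH, THF/H2O, then acid) gives 6.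

**Step 2.**
- What may go wrong: dehydrochlorination of the arylacetyl chloride followed by ketene dimerisation; O-acylation or double acylation; acid-induced cyclodehydration of the activated arene onto the ring carbonyl during enamine hydrolysis.
- Fallback: it replaces the enamine by a magnesium enolate and needs no acidic hydrolysis. It sets out from 2 and comes back at 5. Chloride 2 is treated with 1H-benzotriazole and Et3N in CH2Cl2 to give 1-(1H-benzotriazol-1-yl)-2-(3,5-dimethoxyphenyl)ethan-1-one F5. F5 C-acylates cyclohexanone under soft enolisation (MgBr2·OEt2, iPr2NEt, CH2Cl2, rt) to give 5.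

**Further compounds**
F1 | step 6 | hexadecylmagnesium bromide | CCCCCCCCCCCCCCCC[Mg]Br
F2 | step 6 | dihexadecylzinc | CCCCCCCCCCCCCCCC[Zn]CCCCCCCCCCCCCCCC
F3 | step 3 | 2-(3,5-dimethoxyphenyl)-9-methoxy-3,9-dioxononanoic acid (racemic, transient) | COC(=O)CCCCCC(=O)C(C(=O)O)c1cc(OC)cc(OC)c1
F4 | step 3 | methyl 8-(3,5-dimethoxyphenyl)-7-oxooctanoate | COC(=O)CCCCCC(=O)Cc1cc(OC)cc(OC)c1
F5 | step 2 | 1-(1H-benzotriazol-1-yl)-2-(3,5-dimethoxyphenyl)ethan-1-one | COc1cc(CC(=O)n2nnc3ccccc32)cc(OC)c1
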